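## Retrosynthetic overview
1. Ring B and C2 come last. An arylboronic acid is added enantioselectively (rhodium-catalysed 1,4-addition) to an 8-alkyl-5,7-dihydroxychromone, and no protecting groups are used.
2. The side-chain CH2OH and the free 7-OH both come from reductive opening of a seven-membered aryl lactone fused at O7/C8. C3'' is set by kinetic protonation of the lactone enolate.
3. The key bond is C1''–C2''. The β-carbon of an enal, made nucleophilic as a carbene-bound homoenolate, attacks the exocyclic CH2 of a chromone o-quinone methide in a formal [4+3] annulation. Both carbons are normally electrophiles.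
4. The o-quinone methide comes from the C8 Mannich methiodide of 5,7-dihydroxychromone, which comes from phloroacetophenone. The enal comes from 4-methylpent-3-en-1-ol and a formyl ylide.
5. Ring order: ring A is bought, the pyranone ring C is made first, the temporary oxepinone ring is made and opened again, and ring B is attached last, which turns ring C into the flavanone ring.

Assumption: the sense of induction of the chiral catalyst in step 7 is assigned by analogy with the parent reaction; both antipodes are sold, so a wrong guess is corrected by taking the antipode without changing the route. Both antipodes of the step 4 catalyst are also sold, and the one that gives 4'R is used.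

Locants: in the lactones O1' sits on chromone C7, followed by C2'(=O), C3'(CH3), C4'(prenyl) and C5'H2, which sits on chromone C8. Prenyl means 3-methylbut-2-en-1-yl.

## Route

Step 1
Reactants: 1 4-methylpent-3-en-1-ol; 2 2-(triphenyl-λ5-phosphanylidene)propanal
Product: 4 (2E)-2,6-dimethylhepta-2,5-dienal, via 4-methylpent-3-enal 3 (not isolated)
Conditions: 2-iodoxybenzoic acid (IBX, 1.4 equiv), DMSO, 25 °C, 20 h, 2 (1.3 equiv) present from the start
Reagents that add atoms: none
Why: IBX oxidation gives the labile β,γ-unsaturated aldehyde, and the stabilised ylide already in the flask traps it in an E-selective Wittig olefination before it can slip into conjugation (tandem oxidation–Wittig).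

Step 2
Reactants: 5 2,4,6-trihydroxyacetophenone
Product: 7 5,7-dihydroxy-4H-chromen-4-one, via 4-ethoxy-5,7-dihydroxychromenylium perchlorate 6 (not isolated)
Conditions: HC(OEt)3 (6 equiv), 70% aq HClO4 (1.2 equiv), 25 °C, 12 h; then H2O, 90 °C, 30 min
Reagents that add atoms: triethyl orthoformate CCOC(OCC)OCC; water O
Why: In the orthoformate/perchloric acid chromone synthesis the methyl ketone is C-formylated, closes through one of two equivalent ortho hydroxyls to the benzopyrylium salt and is hydrolysed, and the symmetry of 5 removes any regiochemical question.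

Step 3
Reactants: 7 5,7-dihydroxy-4H-chromen-4-one
Product: 9 (5,7-dihydroxy-4-oxo-4H-chromen-8-yl)-N,N,N-trimethylmethanaminium iodide, via C8 Mannich base 8 (not isolated)
Conditions: Me2NCH2NMe2 (1.05 equiv), 1,4-dioxane, 80 °C, 3 h; evaporate; MeI (1.5 equiv), MeCN, 25 °C, 12 h, filter the salt
Reagents that add atoms: bis(dimethylamino)methane CN(C)CN(C)C; iodomethane CI
Why: The phenolic Mannich reaction of 5,7-dihydroxychromones and 5,7-dihydroxyflavones goes to C8, ortho to the acidic 7-OH, and Menshutkin N-methylation in aprotic MeCN then turns the amine into a tertiary-amine leaving group that cannot later acylate.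

Step 4
Reactants: 9 (5,7-dihydroxy-4-oxo-4H-chromen-8-yl)-N,N,N-trimethylmethanaminium iodide; 4 (2E)-2,6-dimethylhepta-2,5-dienal (2.0 equiv)
Product: 11 (4'R)-3'-methyl-4'-prenyl oxepinone-fused 5-hydroxychromone (both C3' epimers), via o-quinone methide 10 (not isolated)
Conditions: cis-2-mesityl-5a,10b-dihydro-4H,6H-indeno[2,1-b][1,2,4]triazolo[4,3-d][1,4]oxazin-2-ium tetrafluoroborate (20 mol %; the antipode that gives the 4'R lactone), CsOAc (1.3 equiv), 4 Å molecular sieves, degassed THF, 30 °C, 9 added in portions over 8 h
Reagents that add atoms: none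
Why: Proposed new method: acetate deprotonates the acidic 7-OH of 9 and the betaine slowly loses NMe3 to give 10, while the triazolylidene turns enal 4 into the extended Breslow intermediate whose β-carbon (homoenolate) attacks the exocyclic CH2 of 10 on the Si face left open by the indane wall (4'R); rearomatisation, α-protonation and acylation of the 7-phenoxide by the acyl azolium close the lactone and free the carbene, C3' forms without control and is reset in step 5, and the closest known reaction type is the carbene-catalysed enantioselective formal [4+3] annulation of enals with transient CH2-type o-quinone methides, the new elements being the α-branched β-alkyl enal and the ammonium trigger.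

Step 5
Reactants: 11 (4'R)-3'-methyl-4'-prenyl oxepinone-fused 5-hydroxychromone (both C3' epimers)
Product: 14 5,7-dihydroxy-8-[(2R,3R)-4-hydroxy-3-methyl-2-prenylbutyl]-4H-chromen-4-one, via dilithium enolate 12 (not isolated), via cis-lactone 13 (not isolated)
Conditions: LiN(SiMe3)2 (2.1 equiv), THF, −78 °C, 20 min; 2,6-di-tert-butyl-4-methylphenol (1.1 equiv), −78 °C; LiBH4 (3 equiv), −78 to −10 °C; 1 M HCl to pH 5
Reagents that add atoms: none
Why: Deprotonation erases C3', and the flat enolate holds the C4' prenyl group pseudo-axial to avoid allylic 1,2-strain with the C3' methyl, so the bulky phenol protonates the opposite face to give the contra-thermodynamic cis (3'R,4'R) lactone (kinetic enolate protonation), which LiBH4 reduces at once because it is an activated aryl ester of a vinylogous acid while the chromone is masked as its lithium phenoxide (chemoselective borohydride ester reduction).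

Step 6
Reactants: 15 4-bromo-3-methoxyphenol
Product: 18 (4-hydroxy-2-methoxyphenyl)boronic acid, via dilithiated phenoxide 16 (not isolated), via lithium aryltriisopropoxyborate 17 (not isolated)
Conditions: n-BuLi (2.1 equiv), THF, −78 °C, 1 h; B(OiPr)3 (1.5 equiv), −78 to 0 °C; 1 M HCl to pH 6, used within a day
Reagents that add atoms: triisopropyl borate CC(C)OB(OC(C)C)OC(C)C; water O
Why: Bromine–lithium exchange on the lithium phenoxide, helped by the ortho methoxy group, followed by electrophilic borylation and mild hydrolysis, gives the boronic acid without creating a stereocentre.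

Step 7
Reactants: 14 5,7-dihydroxy-8-[(2R,3R)-4-hydroxy-3-methyl-2-prenylbutyl]-4H-chromen-4-one; 18 (4-hydroxy-2-methoxyphenyl)boronic acid (3 equiv, in three portions)
Product: 19 (2S)-5,7-dihydroxy-2-(4-hydroxy-2-methoxyphenyl)-8-[(2R,3R)-4-hydroxy-3-methyl-2-prenylbutyl]-2,3-dihydro-4H-chromen-4-one (target)
Conditions: [RhCl(C2H4)2]2 (2.5 mol %), (1S,4S)-2,5-diphenylbicyclo[2.2.2]octa-2,5-diene (5.5 mol %), aq KOH (10 mol %, premixed 15 min to give the hydroxo complex), 1,4-dioxane/H2O 10:1, 40 °C
Reagents that add atoms: none
Why: In this Hayashi–Miyaura asymmetric 1,4-addition the aryl complex of monovalent rhodium carbometalates C2=C3 of the chromone on the face left open by the C2-symmetric diene, the same facial sense that gives (S)-3-arylcyclohexanones and here gives 2S, overriding the remote side-chain centres, and the essentially neutral medium keeps the 7-OH protonated and prevents retro-oxa-Michael racemisation.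

## Compound list
1 | 4-methylpent-3-en-1-ol | CC(C)=CCCO | starting material
2 | 2-(triphenyl-λ5-phosphanylidene)propanal | CC(C=O)=P(c1ccccc1)(c1ccccc1)c1ccccc1 | starting material
3 | 4-methylpent-3-enal | CC(C)=CCC=O | intermediate
4 | (2E)-2,6-dimethylhepta-2,5-dienal | O=C/C(C)=C/CC=C(C)C | intermediate
5 | 2,4,6-trihydroxyacetophenone | CC(=O)c1c(O)cc(O)cc1O | starting material
6 | 4-ethoxy-5,7-dihydroxychromenylium perchlorate | CCOc1cc[o+]c2cc(O)cc(O)c12.[O-]Cl(=O)(=O)=O | intermediate
7 | 5,7-dihydroxy-4H-chromen-4-one | O=C1C=COc2cc(O)cc(O)c12 | intermediate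
8 | 8-[(dimethylamino)methyl]-5,7-dihydroxy-4H-chromen-4-one | CN(C)Cc1c(O)cc(O)c2C(=O)C=COc12 | intermediate
9 | (5,7-dihydroxy-4-oxo-4H-chromen-8-yl)-N,N,N-trimethylmethanaminium iodide | C[N+](C)(C)Cc1c(O)cc(O)c2C(=O)C=COc12.[I-] | intermediate
10 | 5-hydroxy-8-methylidene-chromene-4,7(8H)-dione (o-quinone methide) | C=C1C(=O)C=C(O)C2=C1OC=CC2=O | intermediate
11 | oxepino[2,3-h]chromene lactone: 5-hydroxychromone fused at O7/C8 to O1'–C2'(=O)–C3'H(CH3)–C4'H(prenyl)–C5'H2; 4'R, both C3' epimers | O=C1Oc2cc(O)c3C(=O)C=COc3c2C[C@@H](CC=C(C)C)C1C | intermediate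
12 | dilithium salt of 11: 5-phenoxide and C2'=C3' lactone enolate, 4'R | [Li+].[Li+].[O-]C1=C(C)[C@H](CC=C(C)C)Cc2c(O1)cc([O-])c1C(=O)C=COc21 | intermediate
13 | cis-(3'R,4'R) lactone | O=C1Oc2cc(O)c3C(=O)C=COc3c2C[C@@H](CC=C(C)C)[C@H]1C | intermediate
14 | 5,7-dihydroxy-8-[(2R,3R)-4-hydroxy-3-methyl-2-(3-methylbut-2-en-1-yl)butyl]-4H-chromen-4-one | O=C1C=COc2c(C[C@@H](CC=C(C)C)[C@@H](C)CO)c(O)cc(O)c12 | intermediate
15 | 4-bromo-3-methoxyphenol | COc1cc(O)ccc1Br | starting material
16 | lithium 4-lithio-3-methoxyphenoxide | COc1cc([O-])ccc1[Li].[Li+] | intermediate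
17 | dilithium (2-methoxy-4-oxidophenyl)triisopropoxyborate | COc1cc([O-])ccc1[B-](OC(C)C)(OC(C)C)OC(C)C.[Li+].[Li+] | intermediate
18 | (4-hydroxy-2-methoxyphenyl)boronic acid | COc1cc(O)ccc1B(O)O | intermediate
19 | (2S)-5,7-dihydroxy-2-(4-hydroxy-2-methoxyphenyl)-8-[(2R,3R)-4-hydroxy-3-methyl-2-(3-methylbut-2-en-1-yl)butyl]-2,3-dihydro-4H-chromen-4-one | COc1cc(O)ccc1[C@@H]1CC(=O)c2c(O)cc(O)c(C[C@@H](CC=C(C)C)[C@@H](C)CO)c2O1 | target

## Step count and risks
Total steps: 7. Longest linear sequence: 5 (steps 2, 3, 4, 5 and 7).

**Step 4 (key annulation).**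
- Risks:
  - The α-branched homoenolate may be too slow.
  - 10 may then be consumed by C6 of unreacted phenoxide or by the carbene.
  - The skipped dienal may drift into conjugation.
- The fallback sets out from 9 (with alcohol 1) and comes back at 11.
- Alcohol 1 is put through the oxidation–Wittig sequence of step 1 with (triphenylphosphoranylidene)acetaldehyde to give (2E)-6-methylhepta-2,5-dienal F1. This α-unbranched enal is the substrate class for which the [4+3] annulation is established.
- With 9 under the step 4 conditions it gives the (4'R)-4'-prenyl lactone lacking the 3'-methyl group F2.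
- The methyl group is then brought in by enolate alkylation (LiN(SiMe3)2 2.1 equiv, MeI 1.05 equiv, THF, −78 °C). Alkylation anti to the prenyl group gives the (3'S,4'R) epimer, which is one of the two components of 11 and is corrected in step 5 like the rest.

**Step 5 (kinetic protonation and selective reduction).**
- Risks:
  - The ring bias may give only a modest cis/trans ratio.
  - The activated aryl-ester enolate may leak into a ketene.
  - The hydride may touch the chromone.
- The fallback sets out from 11 and comes back at 13.
- 11 is trapped with LiN(SiMe3)2 (2.2 equiv) and Me3SiCl as the 5-O-silylated cyclic trimethylsilyl ketene acetal F3.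
- F3 is freed from salts and protonated at −78 °C with 2-propanol (2.2 equiv) under a BINOL-derived N-triflyl thiophosphoramide (5 mol %).
- Face selection then comes from a chiral Brønsted acid matched with the ring bias instead of from the substrate alone.
- The resulting 13 is reduced with LiBH4 as before.

**Step 7 (conjugate arylation of the unprotected chromone).**
- Risks:
  - The acidic 7-OH may protonate the aryl–rhodium species or deactivate the enone as its phenoxide.
  - The electron-rich boronic acid may protodeboronate faster than it adds.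
- The fallback sets out from 14 and comes back at 19.
- TBSCl (2.2 equiv) and imidazole in DMF silylate the 7-OH and the primary OH and leave the chelated 5-OH, giving the bis-silyl chromone F4.
- F4 is a more electrophilic, non-acidic acceptor and takes up 18 under the same rhodium/diene catalyst to give the (2S) bis-silyl flavanone F5.
- Et3N·3HF in THF at 25 °C, which is non-basic and so does not epimerise C2, removes both silyl groups.

## Further compounds
F1 | step 4 | (2E)-6-methylhepta-2,5-dienal | O=C/C=C/CC=C(C)C
F2 | step 4 | (4'R)-4'-prenyl oxepinone-fused 5-hydroxychromone without the 3'-methyl group | O=C1Oc2cc(O)c3C(=O)C=COc3c2C[C@@H](CC=C(C)C)C1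
F3 | step 5 | (4'R) cyclic trimethylsilyl ketene acetal of 11, 5-O-trimethylsilylated | C[Si](C)(C)OC1=C(C)[C@H](CC=C(C)C)Cc2c(O1)cc(O[Si](C)(C)C)c1C(=O)C=COc21
F4 | step 7 | 7-O,4''-O-bis(tert-butyldimethylsilyl) ether of 14 | O=C1C=COc2c(C[C@@H](CC=C(C)C)[C@@H](C)CO[Si](C)(C)C(C)(C)C)c(O[Si](C)(C)C(C)(C)C)cc(O)c12
F5 | step 7 | (2S) 7-O,4''-O-bis(tert-butyldimethylsilyl) ether of 19 | COc1cc(O)ccc1[C@@H]1CC(=O)c2c(O)cc(O[Si](C)(C)C(C)(C)C)c(C[C@@H](CC=C(C)C)[C@@H](C)CO[Si](C)(C)C(C)(C)C)c2O1
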